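**Retrosynthetic overview**

1. The target is a biisoflavone joined D-C3'–G-C8 (D = 7-hydroxyisoflavone half, G = 5,7-dihydroxyisoflavone half). The strategy rests on ring C of each half holding a single methine, D-C2 and G-C2, between O1 and C3.
2. Removing both methines (the phenols being carried as four methyl ethers) leaves a biaryl with two 2-hydroxyaryl benzyl ketones. A twofold one-carbon annulation closes both pyranone rings, then BBr3 frees the phenols.
3. The D-side ketone comes from BF3-mediated acylation of resorcinol by a biaryl arylacetic acid that already carries the G-side ketone.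
4. The biaryl bond comes from a Suzuki coupling of an iodinated 2-hydroxy-4,6-dimethoxydeoxybenzoin with the pinacol boronate of methyl (3-bromo-4-methoxyphenyl)acetate. The deoxybenzoin is made from 3,5-dimethoxyphenol and (4-methoxyphenyl)acetic acid and iodinated next to its chelated hydroxyl.
5. Ring order: the four benzene rings are bought; ring C of D and ring C of G are formed last, in one flask.

Key step: step 8

Remark: the halogen is put on ring A of G after the first acylation, because free 3,5-dimethoxyphenol is expected to be halogenated also between its two methoxy groups, while the chelated hydroxy ketone directs to the carbon next to the free hydroxyl. The biaryl axis carries only small ortho groups and is taken as freely rotating, so no stereochemical element needs control.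

**Route**

Step 1
Reactants: 1 3,5-dimethoxyphenol; 2 (4-methoxyphenyl)acetic acid
Product: 3 1-(2-hydroxy-4,6-dimethoxyphenyl)-2-(4-methoxyphenyl)ethanone
Conditions: BF3·OEt2 (neat), 85 °C; then aq. NaOAc
Reagents that add atoms: none
Why: Friedel–Crafts acylation by the BF3-activated acid should go ortho to the hydroxyl, because BF3 chelation between the ketone oxygen and the ortho hydroxyl favours that position, and the acylated ring is then deactivated toward a second acylation.

Step 2
Reactants: 3 1-(2-hydroxy-4,6-dimethoxyphenyl)-2-(4-methoxyphenyl)ethanone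
Product: 4 1-(2-hydroxy-3-iodo-4,6-dimethoxyphenyl)-2-(4-methoxyphenyl)ethanone
Conditions: NIS (1.0 equiv), CF3CO2H (cat.), MeCN, 0 °C to rt
Reagents that add atoms: N-iodosuccinimide, O=C1CCC(=O)N1I
Why: Electrophilic aromatic iodination should go to C3, ortho to the chelated hydroxyl, which is activated by three oxygen donors and less crowded than C5 between the two methoxy groups, while the anisole ring and the ketone methylene are far less nucleophilic toward one equivalent of NIS; the site is to be checked by NOE (the remaining ring proton should sit next to both methoxy groups) before the material is carried on.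

Step 3
Reactants: 5 (3-bromo-4-methoxyphenyl)acetic acid
Product: 6 methyl (3-bromo-4-methoxyphenyl)acetate
Conditions: MeOH, H2SO4 (cat.), reflux
Reagents that add atoms: methanol, CO
Why: Fischer esterification masks the acid so that it cannot act as an acylating agent or interfere with the palladium steps.

Step 4
Reactants: 6 methyl (3-bromo-4-methoxyphenyl)acetate
Product: 7 methyl [4-methoxy-3-(4,4,5,5-tetramethyl-1,3,2-dioxaborolan-2-yl)phenyl]acetate
Conditions: B2pin2, Pd(dppf)Cl2 (cat.), KOAc, 1,4-dioxane, 90 °C
Reagents that add atoms: bis(pinacolato)diboron, CC1(C)OB(OC1(C)C)B1OC(C)(C)C(C)(C)O1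
Why: Miyaura borylation of the aryl bromide should proceed cleanly, since the weak acetate base neither enolises the arylacetate nor promotes Suzuki homocoupling.

Step 5
Reactants: 4 1-(2-hydroxy-3-iodo-4,6-dimethoxyphenyl)-2-(4-methoxyphenyl)ethanone; 7 methyl [4-methoxy-3-(4,4,5,5-tetramethyl-1,3,2-dioxaborolan-2-yl)phenyl]acetate
Product: 8 methyl [3-[2-hydroxy-4,6-dimethoxy-3-[(4-methoxyphenyl)acetyl]phenyl]-4-methoxyphenyl]acetate
Conditions: Pd(OAc)2 (cat.), SPhos, K3PO4, toluene/H2O, 90 °C
Reagents that add atoms: none
Why: In this Suzuki–Miyaura coupling the aryl iodide should add readily to zerovalent palladium even as the phenoxide, the biaryl phosphine SPhos is suited to transmetalation and reductive elimination at a tri-ortho-substituted centre, and the mild phosphate base should leave the ketone untouched, any ester it hydrolyses being the material that step 6 makes anyway.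

Step 6
Reactants: 8 methyl [3-[2-hydroxy-4,6-dimethoxy-3-[(4-methoxyphenyl)acetyl]phenyl]-4-methoxyphenyl]acetate
Product: 9 [3-[2-hydroxy-4,6-dimethoxy-3-[(4-methoxyphenyl)acetyl]phenyl]-4-methoxyphenyl]acetic acid
Conditions: LiOH, THF/MeOH/H2O, rt; then 1 M HCl
Reagents that add atoms: lithium hydroxide, [Li+].[OH-]
Why: Saponification of the unhindered methyl ester by hydroxide should be selective, because the hindered aryl ketone and the aryl methyl ethers are inert to cold aqueous base.

Step 7
Reactants: 9 [3-[2-hydroxy-4,6-dimethoxy-3-[(4-methoxyphenyl)acetyl]phenyl]-4-methoxyphenyl]acetic acid; 10 resorcinol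
Product: 11 1-[3-[5-[2-(2,4-dihydroxyphenyl)-2-oxoethyl]-2-methoxyphenyl]-2-hydroxy-4,6-dimethoxyphenyl]-2-(4-methoxyphenyl)ethanone
Conditions: resorcinol (2 equiv), BF3·OEt2 (neat), 85 °C; then aq. NaOAc
Reagents that add atoms: none
Why: Friedel–Crafts acylation of resorcinol by the BF3-activated arylacetic acid should occur at C4 (ortho to one hydroxyl, para to the other), and self-acylation should not compete because ring A of G in 9 is already deactivated by its ketone and resorcinol is in excess.

Step 8
Reactants: 11 1-[3-[5-[2-(2,4-dihydroxyphenyl)-2-oxoethyl]-2-methoxyphenyl]-2-hydroxy-4,6-dimethoxyphenyl]-2-(4-methoxyphenyl)ethanone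
Product: 13 7-hydroxy-3-[4-methoxy-3-[5,7-dimethoxy-3-(4-methoxyphenyl)-4-oxo-4H-chromen-8-yl]phenyl]-4H-chromen-4-one, via bis-enaminone 12 (not isolated)
Conditions: DMF, BF3·OEt2 (8 equiv), 50 °C; CH3SO2Cl (6 equiv), 90 °C; then aq. NaOAc
Reagents that add atoms: N,N-dimethylformamide, CN(C)C=O
Why: DMF and CH3SO2Cl form a chloroiminium (Vilsmeier-type) electrophile, and each BF3-chelated 2-hydroxyaryl ketone enolises toward its benzylic CH2, which attacks the iminium carbon and loses HCl to give bis-enaminone 12 (new bonds D-C2–C3 and G-C2–C3). In each half the ortho hydroxyl then adds to the enaminone β-carbon in a 6-endo-trig closure and dimethylamine is eliminated (new bonds D-O1–C2 and G-O1–C2), so that ring C of D and ring C of G both form as pyranones. The closest known reaction is the one-carbon cyclisation of 2-hydroxydeoxybenzoins to isoflavones with DMF, CH3SO2Cl and BF3·OEt2, which tolerates free phenols such as the D-7 hydroxyl. No stereocenter is formed. The selectivity needed is closure of ring C of G through the oxygen next to the biaryl carbon, and it is secured because that oxygen is the only free hydroxyl on ring A of G, the future G-5 and G-7 oxygens being methyl ethers, while on the D half only the chelated hydroxyl is ortho to the ketone. Attack at the two methylenes and not at the arenes is secured by the nucleophilicity of the boron-bound enols and by the acyl deactivation of ring A in both halves.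

Step 9
Reactants: 13 7-hydroxy-3-[4-methoxy-3-[5,7-dimethoxy-3-(4-methoxyphenyl)-4-oxo-4H-chromen-8-yl]phenyl]-4H-chromen-4-one
Product: 14 5,7-dihydroxy-8-[2-hydroxy-5-(7-hydroxy-4-oxo-4H-chromen-3-yl)phenyl]-3-(4-hydroxyphenyl)-4H-chromen-4-one
Conditions: BBr3 (excess), CH2Cl2, −78 °C to rt; then H2O
Reagents that add atoms: none
Why: BBr3 ether cleavage (Lewis acid–base complexation, then bromide attack at methyl) should remove all four methyl groups while the pyranone rings stay closed, and the low temperature avoids the hot-acid ring opening and reclosure that could move the aryl group from G-C8 to G-C6 once the G-5 hydroxyl is free.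

**Compound list**

1 | 3,5-dimethoxyphenol | COc1cc(O)cc(OC)c1 | starting material
2 | (4-methoxyphenyl)acetic acid | COc1ccc(CC(=O)O)cc1 | starting material
3 | 1-(2-hydroxy-4,6-dimethoxyphenyl)-2-(4-methoxyphenyl)ethanone | COc1ccc(CC(=O)c2c(O)cc(OC)cc2OC)cc1 | intermediate
4 | 1-(2-hydroxy-3-iodo-4,6-dimethoxyphenyl)-2-(4-methoxyphenyl)ethanone | COc1ccc(CC(=O)c2c(O)c(I)c(OC)cc2OC)cc1 | intermediate
5 | (3-bromo-4-methoxyphenyl)acetic acid | COc1ccc(CC(=O)O)cc1Br | starting material
6 | methyl (3-bromo-4-methoxyphenyl)acetate | COC(=O)Cc1ccc(OC)c(Br)c1 | intermediate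
7 | methyl [4-methoxy-3-(4,4,5,5-tetramethyl-1,3,2-dioxaborolan-2-yl)phenyl]acetate | COC(=O)Cc1ccc(OC)c(c1)B1OC(C)(C)C(C)(C)O1 | intermediate
8 | methyl [3-[2-hydroxy-4,6-dimethoxy-3-[(4-methoxyphenyl)acetyl]phenyl]-4-methoxyphenyl]acetate | COC(=O)Cc1ccc(OC)c(c1)-c1c(O)c(C(=O)Cc2ccc(OC)cc2)c(OC)cc1OC | intermediate
9 | [3-[2-hydroxy-4,6-dimethoxy-3-[(4-methoxyphenyl)acetyl]phenyl]-4-methoxyphenyl]acetic acid | OC(=O)Cc1ccc(OC)c(c1)-c1c(O)c(C(=O)Cc2ccc(OC)cc2)c(OC)cc1OC | intermediate
10 | resorcinol | Oc1cccc(O)c1 | starting material
11 | 1-[3-[5-[2-(2,4-dihydroxyphenyl)-2-oxoethyl]-2-methoxyphenyl]-2-hydroxy-4,6-dimethoxyphenyl]-2-(4-methoxyphenyl)ethanone | COc1ccc(CC(=O)c2c(OC)cc(OC)c(-c3cc(CC(=O)c4ccc(O)cc4O)ccc3OC)c2O)cc1 | intermediate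
12 | 1-[3-[5-[3-(dimethylamino)-1-(2,4-dihydroxyphenyl)-1-oxoprop-2-en-2-yl]-2-methoxyphenyl]-2-hydroxy-4,6-dimethoxyphenyl]-3-(dimethylamino)-2-(4-methoxyphenyl)prop-2-en-1-one (bis-enaminone, alkene geometries not fixed) | COc1ccc(C(=CN(C)C)C(=O)c2c(OC)cc(OC)c(-c3cc(C(=CN(C)C)C(=O)c4ccc(O)cc4O)ccc3OC)c2O)cc1 | intermediate
13 | 7-hydroxy-3-[4-methoxy-3-[5,7-dimethoxy-3-(4-methoxyphenyl)-4-oxo-4H-chromen-8-yl]phenyl]-4H-chromen-4-one | O=c1c(-c2ccc(OC)c(-c3c(OC)cc(OC)c4c(=O)c(-c5ccc(OC)cc5)coc34)c2)coc2cc(O)ccc12 | intermediate
14 | 5,7-dihydroxy-8-[2-hydroxy-5-(7-hydroxy-4-oxo-4H-chromen-3-yl)phenyl]-3-(4-hydroxyphenyl)-4H-chromen-4-one | O=c1c(-c2ccc(O)c(-c3c(O)cc(O)c4c(=O)c(-c5ccc(O)cc5)coc34)c2)coc2cc(O)ccc12 | target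

**Step count**

Total: 9 steps. Longest linear sequence: 7 steps (steps 1, 2, 5, 6, 7, 8, 9, or equally steps 3, 4, 5, 6, 7, 8, 9).

**Steps most likely to fail**

Step 8. The methylene on the G half sits beside a ketone flanked by two ortho substituents and by the biaryl, so its aminomethylenation may lag behind that of the D half. The reaction could then stall at half-cyclised material, and the free D-7 hydroxyl may be formylated or sulfonylated under forcing conditions. The fallback closes the two rings one after the other, the hindered one first on a simpler substrate and with a different one-carbon donor. It sets out from compound 8 and comes back at compound 13. Compound 8, which has no free non-chelated phenol or acid that an amide acetal could methylate, would be heated with N,N-dimethylformamide dimethyl acetal (toluene, 90 °C; then AcOH) to give methyl [3-[5,7-dimethoxy-3-(4-methoxyphenyl)-4-oxo-4H-chromen-8-yl]-4-methoxyphenyl]acetate F1. Acidic hydrolysis (2 M HCl, 1,4-dioxane, 80 °C), chosen because the pyranone opens in alkali, would give [3-[5,7-dimethoxy-3-(4-methoxyphenyl)-4-oxo-4H-chromen-8-yl]-4-methoxyphenyl]acetic acid F2. BF3·OEt2 acylation of resorcinol 10 would then give 8-[5-[2-(2,4-dihydroxyphenyl)-2-oxoethyl]-2-methoxyphenyl]-5,7-dimethoxy-3-(4-methoxyphenyl)-4H-chromen-4-one F3. A single annulation with DMF, CH3SO2Cl and BF3·OEt2 on the unhindered resorcinol ketone of F3 would give 13.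

Step 5. Transmetalation and reductive elimination at the tri-ortho-substituted, phenoxide-bearing arylpalladium intermediate may be slow. That would allow protodeiodination of 4, protodeboronation of 7 or α-arylation of the enolisable ketone to compete. The fallback closes ring C of G before the coupling, which removes both the phenoxide and the acidic methylene. It sets out from compound 4 and comes back at compound 13. Compound 4 would be treated with N,N-dimethylformamide dimethyl acetal (toluene, 90 °C; then AcOH) to give 8-iodo-5,7-dimethoxy-3-(4-methoxyphenyl)-4H-chromen-4-one F4. Suzuki coupling of F4 with boronate 7 (Pd(PPh3)4, K2CO3, 1,4-dioxane/H2O, 80 °C) would give the isoflavone ester F1 that also stands in the fallback to step 8. From there the same operations follow: acid hydrolysis to the acid F2, acylation of resorcinol 10 to the ketone F3 and a single annulation to 13.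

Step 2. Iodination may lack site selectivity: attack at C5 between the two methoxy groups, double iodination, or halogenation of the ketone methylene. The fallback inverts the order of halogenation and acylation and relies on amine-directed ortho-halogenation of the free phenol. It sets out from compound 1 and comes back at compound 8. Compound 1 would be brominated with NBS and catalytic diisopropylamine (CH2Cl2, −78 °C to 0 °C) to give 2-bromo-3,5-dimethoxyphenol F5; its symmetrical 4-bromo isomer is easy to recognise and to separate at this stage. BF3·OEt2 acylation of F5 with acid 2 at the single remaining ortho position would give 1-(3-bromo-2-hydroxy-4,6-dimethoxyphenyl)-2-(4-methoxyphenyl)ethanone F6. Suzuki coupling of F6 with boronate 7 under the conditions of step 5 would give 8.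

**Further compounds**

F1 | step 8 | methyl [3-[5,7-dimethoxy-3-(4-methoxyphenyl)-4-oxo-4H-chromen-8-yl]-4-methoxyphenyl]acetate | COC(=O)Cc1ccc(OC)c(c1)-c1c(OC)cc(OC)c2c(=O)c(-c3ccc(OC)cc3)coc12
F2 | step 8 | [3-[5,7-dimethoxy-3-(4-methoxyphenyl)-4-oxo-4H-chromen-8-yl]-4-methoxyphenyl]acetic acid | OC(=O)Cc1ccc(OC)c(c1)-c1c(OC)cc(OC)c2c(=O)c(-c3ccc(OC)cc3)coc12
F3 | step 8 | 8-[5-[2-(2,4-dihydroxyphenyl)-2-oxoethyl]-2-methoxyphenyl]-5,7-dimethoxy-3-(4-methoxyphenyl)-4H-chromen-4-one | O=C(Cc1ccc(OC)c(c1)-c1c(OC)cc(OC)c2c(=O)c(-c3ccc(OC)cc3)coc12)c1ccc(O)cc1O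
F4 | step 5 | 8-iodo-5,7-dimethoxy-3-(4-methoxyphenyl)-4H-chromen-4-one | COc1ccc(cc1)-c1coc2c(I)c(OC)cc(OC)c2c1=O
F5 | step 2 | 2-bromo-3,5-dimethoxyphenol | COc1cc(O)c(Br)c(OC)c1
F6 | step 2 | 1-(3-bromo-2-hydroxy-4,6-dimethoxyphenyl)-2-(4-methoxyphenyl)ethanone | COc1ccc(CC(=O)c2c(O)c(Br)c(OC)cc2OC)cc1
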